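**Strategy**

Ring C is cut at the acyloin bond between the C4 carbonyl and the C3 carbinol carbon. The precursor is an open aryl ether: a ring A salicylaldehyde (formyl carbon = C4) whose phenolic oxygen (O1) carries a racemic CH(aryl)–CO–CO2allyl unit (C2, C3). A chiral triazolylidene closes ring C by an intramolecular crossed benzoin reaction. The step exploits the fact that C2 is α to the keto ester before closure, so it epimerizes, but is fixed afterwards; one operation therefore forms ring C, the C4 ketone and the C3 carbinol and sets C2 by dynamic kinetic resolution. The extra ester leaves as CO2 during the final global deallylation, which re-sets C3 trans.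

Key step: step 7

Assumption: 2,4,6-trihydroxy-3-methylbenzaldehyde (10) is treated as a purchasable building block; which antipode of the triazolium salt leads to the 2R series must be settled by experiment, and the route is written for the one that does.

Shorthand: geranyl = (2E)-3,7-dimethylocta-2,6-dien-1-yl; allyl = prop-2-en-1-yl.

**Route**

Step 1
Reactants: 1 4-hydroxybenzaldehyde; 2 geranyl bromide
Product: 3 3-geranyl-4-hydroxybenzaldehyde
Conditions: KOH, H2O, 23 °C; then dilute HCl
Reagents that add atoms: none
Why: Aqueous-alkali C-allylation of the phenoxide (ambident Williamson-type alkylation), in which hydrogen bonding of water to the phenoxide oxygen diverts the primary allylic bromide to the ortho carbon (para is blocked) and SN2 attack at C1 of the bromide keeps the E-olefin.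

Step 2
Reactants: 3 3-geranyl-4-hydroxybenzaldehyde
Product: 4 4-(allyloxy)-3-geranylbenzaldehyde
Conditions: allyl bromide, K2CO3, acetone, reflux
Reagents that add atoms: allyl bromide, C=CCBr
Why: Williamson ether synthesis masks the phenol so that the aldehyde stays electrophilic in the Darzens step, with a group that can later be removed under neutral palladium catalysis without touching the geranyl olefins.

Step 3
Reactants: 5 dichloroacetic acid; 6 allyl alcohol
Product: 7 allyl dichloroacetate
Conditions: p-toluenesulfonic acid (cat.), cyclohexane, reflux, azeotropic removal of water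
Reagents that add atoms: none
Why: Fischer esterification pulled to completion by removal of water.

Step 4
Reactants: 4 4-(allyloxy)-3-geranylbenzaldehyde; 7 allyl dichloroacetate
Product: 9 allyl 3-[4-(allyloxy)-3-geranylphenyl]-3-chloro-2-oxopropanoate (racemic), via chloroglycidic ester 8 (not isolated)
Conditions: NaN(SiMe3)2, THF, −78 °C to 23 °C
Reagents that add atoms: none
Why: Darzens condensation of the dichloroacetate enolate with the aldehyde gives the α-chloroglycidic ester, which on warming should open at the benzylic carbon with 1,2-chloride shift (α-chloroepoxide to α-chloroketone isomerization, assisted by the para-alkoxy group); the stereocenter is racemic by design.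

Step 5
Reactants: 10 2,4,6-trihydroxy-3-methylbenzaldehyde
Product: 11 4-(allyloxy)-2,6-dihydroxy-3-methylbenzaldehyde
Conditions: allyl bromide (1.0 equiv), K2CO3 (1.0 equiv), DMF, 0 °C to 23 °C
Reagents that add atoms: allyl bromide, C=CCBr
Why: Williamson etherification at the most acidic hydroxyl, the one para to the formyl group, which alone of the three is not hydrogen-bonded to the carbonyl oxygen.

Step 6
Reactants: 11 4-(allyloxy)-2,6-dihydroxy-3-methylbenzaldehyde; 9 allyl 3-[4-(allyloxy)-3-geranylphenyl]-3-chloro-2-oxopropanoate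
Product: 12 allyl 3-[5-(allyloxy)-2-formyl-3-hydroxy-4-methylphenoxy]-3-[4-(allyloxy)-3-geranylphenyl]-2-oxopropanoate (racemic)
Conditions: K2CO3, acetone, 0 °C to 23 °C
Reagents that add atoms: none
Why: Williamson-type SN2 displacement of the doubly activated (benzylic, α-keto) chloride by the phenoxide, in which the hydroxyl next to the ring C–H should be alkylated because the methyl-flanked hydroxyl is more hindered and stays locked in the hydrogen bond to the formyl group, which also stops a second alkylation; the new stereocenter is racemic by design.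

Step 7
Reactants: 12 allyl 3-[5-(allyloxy)-2-formyl-3-hydroxy-4-methylphenoxy]-3-[4-(allyloxy)-3-geranylphenyl]-2-oxopropanoate
Product: 13 allyl (2R,3R)-7-(allyloxy)-2-[4-(allyloxy)-3-geranylphenyl]-3,5-dihydroxy-6-methyl-4-oxochromane-3-carboxylate
Conditions: the appropriate enantiomer of cis-2-(pentafluorophenyl)-5a,10b-dihydro-4H,6H-indeno[2,1-b][1,2,4]triazolo[4,3-d][1,4]oxazin-2-ium tetrafluoroborate (15 mol %), K2CO3 (0.5 equiv), t-BuOMe, 23 °C, argon
Reagents that add atoms: none
Why: Proposed new method: the triazolylidene adds to the formyl group (the only aldehyde present, activated by the hydrogen bond from the neighbouring hydroxyl), the resulting enaminol acts as an acyl anion equivalent and attacks the ketone of the α-keto ester, and proton transfer then releases the carbene. The closest known reaction types are the carbene-catalysed intramolecular aldehyde–ketone crossed benzoin cyclization to 3-hydroxychroman-4-ones and the dynamic kinetic asymmetric cross-benzoin addition to β-stereogenic α-keto esters; their combination on an α-aryloxy keto ester is the new element. Ring C closes in the 6-exo-trig mode. C3 is set by the ketone face that the aminoindanol-derived catalyst leaves open, and C2 is set by dynamic kinetic resolution, since the enantiomers of 12 interconvert through the enolate under K2CO3 and only the one that places the aryl group pseudo-equatorial in the closing half-chair is expected to cyclize quickly. The step needs chemoselectivity for one acyl anion donor, secured because a keto ester cannot form one, and epimerization faster than closure, secured by the C2–H being flanked by aryl, aryloxy and 1,2-dicarbonyl groups. The reversible aldol addition of the C2 enolate to the formyl group is the competing pathway that the carbene must outrun.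

Step 8
Reactants: 13 allyl (2R,3R)-7-(allyloxy)-2-[4-(allyloxy)-3-geranylphenyl]-3,5-dihydroxy-6-methyl-4-oxochromane-3-carboxylate
Product: 16 (2R,3R)-3,5,7-trihydroxy-2-(3-geranyl-4-hydroxyphenyl)-6-methylchroman-4-one (target), via keto acid 14 (not isolated), via enediol 15 (not isolated)
Conditions: Pd(PPh3)4 (5 mol %), morpholine, degassed THF, 23 °C to 40 °C, argon; then AcOH
Reagents that add atoms: none
Why: Tsuji–Trost deallylation with zerovalent palladium transfers all three allyl groups to morpholine, the freed β-keto acid decarboxylates to the enediol, and ketonization with amine-mediated equilibration should give the conjugated, hydrogen-bonded C4 ketone with the C3 hydroxyl equatorial and trans to the C2 aryl group, so either C3 epimer of 13 converges on (2R,3R).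

**Compound list**

1 | 4-hydroxybenzaldehyde | O=Cc1ccc(O)cc1 | starting material
2 | geranyl bromide, (2E)-1-bromo-3,7-dimethylocta-2,6-diene | CC(C)=CCC/C(C)=C/CBr | starting material
3 | 3-[(2E)-3,7-dimethylocta-2,6-dien-1-yl]-4-hydroxybenzaldehyde | CC(C)=CCC/C(C)=C/Cc1cc(C=O)ccc1O | intermediate
4 | 4-(allyloxy)-3-[(2E)-3,7-dimethylocta-2,6-dien-1-yl]benzaldehyde | CC(C)=CCC/C(C)=C/Cc1cc(C=O)ccc1OCC=C | intermediate
5 | dichloroacetic acid | OC(=O)C(Cl)Cl | starting material
6 | allyl alcohol (prop-2-en-1-ol) | OCC=C | starting material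
7 | allyl dichloroacetate | C=CCOC(=O)C(Cl)Cl | intermediate
8 | allyl 3-[4-(allyloxy)-3-geranylphenyl]-2-chlorooxirane-2-carboxylate (racemic, diastereomer mixture) | C=CCOC(=O)C1(Cl)OC1c1ccc(OCC=C)c(C/C=C(\C)CCC=C(C)C)c1 | intermediate (not isolated)
9 | allyl 3-[4-(allyloxy)-3-geranylphenyl]-3-chloro-2-oxopropanoate (racemic) | C=CCOC(=O)C(=O)C(Cl)c1ccc(OCC=C)c(C/C=C(\C)CCC=C(C)C)c1 | intermediate
10 | 2,4,6-trihydroxy-3-methylbenzaldehyde | Cc1c(O)cc(O)c(C=O)c1O | starting material
11 | 4-(allyloxy)-2,6-dihydroxy-3-methylbenzaldehyde | Cc1c(OCC=C)cc(O)c(C=O)c1O | intermediate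
12 | allyl 3-[5-(allyloxy)-2-formyl-3-hydroxy-4-methylphenoxy]-3-[4-(allyloxy)-3-geranylphenyl]-2-oxopropanoate (racemic) | C=CCOC(=O)C(=O)C(Oc1cc(OCC=C)c(C)c(O)c1C=O)c1ccc(OCC=C)c(C/C=C(\C)CCC=C(C)C)c1 | intermediate
13 | allyl (2R,3R)-7-(allyloxy)-2-[4-(allyloxy)-3-geranylphenyl]-3,5-dihydroxy-6-methyl-4-oxochromane-3-carboxylate (drawn 3R; C3 is re-set in step 8) | CC(C)=CCC/C(C)=C/Cc1cc([C@H]2Oc3cc(OCC=C)c(C)c(O)c3C(=O)[C@@]2(O)C(=O)OCC=C)ccc1OCC=C | intermediate
14 | (2R,3R)-2-(3-geranyl-4-hydroxyphenyl)-3,5,7-trihydroxy-6-methyl-4-oxochromane-3-carboxylic acid | CC(C)=CCC/C(C)=C/Cc1cc([C@H]2Oc3cc(O)c(C)c(O)c3C(=O)[C@@]2(O)C(O)=O)ccc1O | intermediate (not isolated)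
15 | (2R)-2-(3-geranyl-4-hydroxyphenyl)-6-methyl-2H-chromene-3,4,5,7-tetrol | CC(C)=CCC/C(C)=C/Cc1cc([C@H]2Oc3cc(O)c(C)c(O)c3C(O)=C2O)ccc1O | intermediate (not isolated)
16 | (2R,3R)-3,5,7-trihydroxy-2-{4-hydroxy-3-[(2E)-3,7-dimethylocta-2,6-dien-1-yl]phenyl}-6-methyl-2,3-dihydro-4H-chromen-4-one | CC(C)=CCC/C(C)=C/Cc1cc([C@H]2Oc3cc(O)c(C)c(O)c3C(=O)[C@@H]2O)ccc1O | target

**Step count and risks**

Total step count: 8. Longest linear sequence: 6 (steps 1, 2, 4, 6, 7, 8).

Steps most likely to fail:

Step 7 (carries the label). What may go wrong: slow carbene addition to the di-ortho-substituted, electron-rich formyl group; epimerization at C2 too slow relative to ring closure, or weak matching between catalyst and substrate, so that enantiomeric purity at C2 erodes; reversible aldol closure of the C2 enolate onto the aldehyde draining material. The fallback uses known chemistry, sets out from 12 and comes back at 13. Compound 12 is cyclized with the achiral carbene generated from 2-mesityl-6,7-dihydro-5H-pyrrolo[2,1-c][1,2,4]triazol-2-ium chloride and 1,8-diazabicyclo[5.4.0]undec-7-ene in THF, the established intramolecular aldehyde–ketone crossed benzoin. This should give racemic material, that is 13 together with its mirror image, allyl (2S,3S)-7-(allyloxy)-2-[4-(allyloxy)-3-geranylphenyl]-3,5-dihydroxy-6-methyl-4-oxochromane-3-carboxylate F1. The enantiomers are then separated by preparative chromatography on a cellulose tris(3,5-dimethylphenylcarbamate) phase, and 13 re-enters at step 8.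

Step 6. What may go wrong: enolization of the chloro keto ester or of the product under carbonate, followed by aldol closure onto the formyl group or hydrolysis, outpacing O-alkylation; partial alkylation at the methyl-flanked hydroxyl. The fallback sets out from 9 (with 11) and comes back at 12; it makes the ether bond under neutral conditions by carbene O–H insertion. Reductive dechlorination of 9 with Zn in AcOH should give allyl 3-[4-(allyloxy)-3-geranylphenyl]-2-oxopropanoate F2. Regitz diazo transfer with 4-acetamidobenzenesulfonyl azide and 1,8-diazabicyclo[5.4.0]undec-7-ene in MeCN should give allyl 3-[4-(allyloxy)-3-geranylphenyl]-3-diazo-2-oxopropanoate F3. Slow addition of F3 to 11 and Rh2(OAc)4 in CH2Cl2 should insert the carbene into the less hindered phenolic O–H bond and return 12.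

Step 8. What may go wrong: air oxidation of the transient enediol to the flavonol, ketonization toward C3 instead of C4, or epimerization at C2 by ring opening under the amine. The fallback sets out from 13 and comes back at 16; it caps the C3 oxygen so that no free enediol is formed.
- Silylation of the tertiary and the phenolic hydroxyl of 13 with t-BuMe2SiOTf and 2,6-lutidine in CH2Cl2 should give allyl (2R,3R)-7-(allyloxy)-2-[4-(allyloxy)-3-geranylphenyl]-3,5-bis(tert-butyldimethylsilyloxy)-6-methyl-4-oxochromane-3-carboxylate F4.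
- The same Pd(PPh3)4 and morpholine treatment should then give (2R,3R)-3,5-bis(tert-butyldimethylsilyloxy)-2-(3-geranyl-4-hydroxyphenyl)-7-hydroxy-6-methyl-4-oxochromane-3-carboxylic acid F5.
- F5 should lose CO2 to (2R)-3,5-bis(tert-butyldimethylsilyloxy)-2-(3-geranyl-4-hydroxyphenyl)-6-methyl-2H-chromene-4,7-diol F6, an enol that can ketonize only at C4.
- Ketonization should give (2R,3R)-3,5-bis(tert-butyldimethylsilyloxy)-2-(3-geranyl-4-hydroxyphenyl)-7-hydroxy-6-methylchroman-4-one F7.
- HF·pyridine in THF removes both silyl groups; brief exposure to mild base equilibrates any C3 epimer to the trans isomer 16.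

Further compounds
F1 | step 7 | allyl (2S,3S)-7-(allyloxy)-2-[4-(allyloxy)-3-geranylphenyl]-3,5-dihydroxy-6-methyl-4-oxochromane-3-carboxylate | CC(C)=CCC/C(C)=C/Cc1cc([C@@H]2Oc3cc(OCC=C)c(C)c(O)c3C(=O)[C@]2(O)C(=O)OCC=C)ccc1OCC=C
F2 | step 6 | allyl 3-[4-(allyloxy)-3-geranylphenyl]-2-oxopropanoate | C=CCOC(=O)C(=O)Cc1ccc(OCC=C)c(C/C=C(\C)CCC=C(C)C)c1
F3 | step 6 | allyl 3-[4-(allyloxy)-3-geranylphenyl]-3-diazo-2-oxopropanoate | C=CCOC(=O)C(=O)C(=[N+]=[N-])c1ccc(OCC=C)c(C/C=C(\C)CCC=C(C)C)c1
F4 | step 8 | allyl (2R,3R)-7-(allyloxy)-2-[4-(allyloxy)-3-geranylphenyl]-3,5-bis(tert-butyldimethylsilyloxy)-6-methyl-4-oxochromane-3-carboxylate | CC(C)=CCC/C(C)=C/Cc1cc([C@H]2Oc3cc(OCC=C)c(C)c(O[Si](C)(C)C(C)(C)C)c3C(=O)[C@@]2(O[Si](C)(C)C(C)(C)C)C(=O)OCC=C)ccc1OCC=C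
F5 | step 8 | (2R,3R)-3,5-bis(tert-butyldimethylsilyloxy)-2-(3-geranyl-4-hydroxyphenyl)-7-hydroxy-6-methyl-4-oxochromane-3-carboxylic acid | CC(C)=CCC/C(C)=C/Cc1cc([C@H]2Oc3cc(O)c(C)c(O[Si](C)(C)C(C)(C)C)c3C(=O)[C@@]2(O[Si](C)(C)C(C)(C)C)C(O)=O)ccc1O
F6 | step 8 | (2R)-3,5-bis(tert-butyldimethylsilyloxy)-2-(3-geranyl-4-hydroxyphenyl)-6-methyl-2H-chromene-4,7-diol | CC(C)=CCC/C(C)=C/Cc1cc([C@H]2Oc3cc(O)c(C)c(O[Si](C)(C)C(C)(C)C)c3C(O)=C2O[Si](C)(C)C(C)(C)C)ccc1O
F7 | step 8 | (2R,3R)-3,5-bis(tert-butyldimethylsilyloxy)-2-(3-geranyl-4-hydroxyphenyl)-7-hydroxy-6-methylchroman-4-one | CC(C)=CCC/C(C)=C/Cc1cc([C@H]2Oc3cc(O)c(C)c(O[Si](C)(C)C(C)(C)C)c3C(=O)[C@@H]2O[Si](C)(C)C(C)(C)C)ccc1O
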